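Follow the fraction left, not the fraction made: in the alder flask, where starting complex takes up incoming ligand stepwise at constant volume and temperature, I ask at each reading what fraction of the final level of complex with two exchanged is still missing.

- alder: starting complex 1.5 M; incoming ligand 3 M; temperature 0 °C; the very flask that is asked about, followed so far
- flask: starting complex 1.5 M; incoming ligand 3.00 M; temperature 0 °C; time 6.0 h

alder run (percent of the starting complex charged): time / h: complex with two exchanged / % = 0.417: 6.0; 0.667: 11.0; 1.33: 17.9; 2.50: 22.7; 5.00: 24.3

(each reading ± 0.5 percentage points)

- alpha: at 6.0 h take out 90% of the complex with two exchanged then present, then wait 3.0 h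
- theta: change nothing and wait 3.0 h more
- zeta: at 6.0 h raise the temperature by 20 K, then wait 3.0 h

- what is taken out of complex with two exchanged is counted as made
- the earlier runs do not show what temperature does; that part of a forecast is a guess

- complex with two exchanged, in percent of the starting complex first charged, at 6.0 h
- what to do for the largest gain in complex with two exchanged; "none" if nothing gains more than 2 percentage points (alpha / theta / zeta / none)
- complex with two exchanged present, with what was taken out counted in, in percent of the starting complex first charged, after alpha
- complex with two exchanged present, with what was taken out counted in, in percent of the starting complex first charged, after theta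

In the first instants the flask shows an induction period: 6.0% by 0.417 h, then 5 percentage points in the next 0.250 h, a rise faster than the opening one, as a second exchange needs its predecessor to build up. In the middle I take the last reading, 24.3%, as the level and form ([level] − [complex with two exchanged])/[level], which falls from 54.7% at 0.667 h to 6.58% at 2.50 h. That gives the gap half-time, the time in which the missing fraction halves, 0.600 h, a reading that carries the scatter. At the last reading, complex with two exchanged accounts for 24.3% of the charge of incoming ligand, and 75.7% of the starting complex stands elsewhere, unseen by these readings.

So I reckon 24.3% for the flask at 6.0 h, with an estimated gap of 0.028 points, smaller than the margin, so I expect theta to gain too little to count. Alpha takes out 21.9% on this reckoning and reopens a gap, and the 3.0 h that follow are 5.00 half-times if the rate holds, so I put alpha before theta; how far the flask regrows the readings do not say, and I name no figure, and what zeta does is a guess, so my choice of alpha over zeta is a guess too.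

The forecast gives 24.6%, 24.8% after theta and 36% after alpha, and chooses alpha, reasoning: “Ligand is not exhausted, so the likeliest cause is reversibility, with released ligand pushing back.”

The flask gives 25.0%, 25.2% after theta and 33.6% after alpha; the gains are 8.6 points for alpha, 0.19 points for theta and −12 points for zeta, so the choice is alpha.

    2 starting complex → self-condensation product (k = 1.06 × 10⁻⁴ M⁻¹ s⁻¹, Ea = 52.0 kJ mol⁻¹)
    complex with one exchanged + incoming ligand ⇌ leaving ligand + complex with two exchanged (K = 0.760, k = 2.53 × 10⁻⁴ M⁻¹ s⁻¹, Ea = 71.0 kJ mol⁻¹, ΔH = −44.0 kJ mol⁻¹)
    starting complex + incoming ligand ⇌ leaving ligand + complex with one exchanged (K = 1.92, k = 4.50 × 10⁻⁵ M⁻¹ s⁻¹, Ea = 53.0 kJ mol⁻¹, ΔH = −33.0 kJ mol⁻¹)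
    (constants at 0 °C)

Now run the same charge at −25 °C: this neighbour shows 5.33% of complex with two exchanged at 6.0 h. Held against the level read in the alder run, which no run shows for this neighbour, its missing fraction is 78.1%, which is 0.357 half-times counted from the charge, against a reckoned 10.0 in the alder flask, and so an estimated gap half-time of 16.8 h on that assumption. This neighbour still has 48% of its starting complex unbound.

(Readings and results are calculated with made-up constants, noise included.)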